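**Strategy.** Everything rests on closing the cyclobutane (C4–C5–C11–C10; longipinane numbering, C1 = enone carbonyl, C7–C9 = triol carbons) last, through the C4–C10 bond. The structure offers the handle: the C9 oxygen is anti to the C4–C10 bond across C9–C10, which is the signature of an epoxide opening. The precursor is a cis-fused bicyclo[5.4.0]undecene carrying a C9–C10 epoxide and a C3 silyl enol ether, the latter installed regiospecifically by the Diels–Alder reaction that builds the six-membered ring. A Lewis acid makes C4 attack the tertiary epoxide carbon (4-exo), which sets C4 and C10 and frees the C9 hydroxyl in one operation.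

Key step: step 11

Remark on numbering: skeleton atoms carry the target's longipinane numbers throughout; C1–C2–C3–C4–C5–C11 is the six-membered ring, C5–C6–C7–C8–C9–C10–C11 the seven-membered ring, C6 bears two methyls and C10 one. "4,10-seco" means the C4–C10 bond is absent; "3-demethyl" means the C3 methyl is not yet present. TBS = tert-butyldimethylsilyl.

Remark on one formula: the SMILES of the Tebbe reagent shows the chloride on titanium and the methylene between titanium and aluminium; in the reagent the chloride also bridges to aluminium.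

Assumption: in step 4 the chiral oxazaborolidinium catalyst, not the remote C7 centre, fixes the π-face; the (S)-catalyst is taken to be the enantiomer that gives 7.

Step 1
Reactants: 1 (S)-pantolactone
Product: 2 (2S)-2,4-dihydroxy-N-methoxy-N,3,3-trimethylbutanamide
Conditions: MeNH(OMe)·HCl, AlMe3, CH2Cl2, 0 → 25 °C
Reagents that add atoms: N,O-dimethylhydroxylamine hydrochloride, CNOC.Cl
Why: Weinreb aminolysis of the lactone by the aluminium amide should open the ring without touching the carbinol centre.

Step 2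
Reactants: 2 Weinreb amide diol
Product: 4 (2S,4E)-2-hydroxy-N-methoxy-N,3,3-trimethyl-6-oxohept-4-enamide, via aldehyde 3 (not isolated)
Conditions: TEMPO (cat.), PhI(OAc)2, CH2Cl2, 25 °C; then Ph3P=CHC(O)CH3, 40 °C
Reagents that add atoms: 1-(triphenylphosphoranylidene)propan-2-one, CC(=O)C=P(c1ccccc1)(c1ccccc1)c1ccccc1
Why: The nitroxyl oxidation should take the primary alcohol in preference to the secondary one, and the non-enolisable aldehyde should undergo E-selective Wittig olefination with the stabilised ylide.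

Step 3
Reactants: 4 hydroxy enone
Product: 5 (2S,4E)-2,6-bis(TBSO)-N-methoxy-N,3,3-trimethylhepta-4,6-dienamide
Conditions: TBSOTf (2.5 equiv), Et3N, CH2Cl2, −78 → 0 °C
Reagents that add atoms: tert-butyldimethylsilyl triflate, CC(C)(C)[Si](C)(C)OS(=O)(=O)C(F)(F)F
Why: Soft enolisation of the methyl ketone can only give the 2-silyloxy-1,3-diene because the γ-carbon is quaternary, and the secondary alcohol is silylated in the same operation.

Step 4
Reactants: 5 silyloxy diene; 6 methyl vinyl ketone
Product: 7 (2S)-3-[(1S,6R)-6-acetyl-3-(TBSO)cyclohex-2-en-1-yl]-2-(TBSO)-N-methoxy-N,3-dimethylbutanamide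
Conditions: (S)-o-tolyl-CBS-oxazaborolidinium triflimide (20 mol%), CH2Cl2, −78 → −40 °C
Reagents that add atoms: none
Why: In this catalytic asymmetric Diels–Alder reaction the silyloxy group and the alkyl terminus direct C2 to the enone β-carbon (C1) and C5 to the α-carbon (C11), the endo transition state should give cis C5/C11, the catalyst-bound enone face fixes both centres relative to C7, and the adduct carries the C3=C4 silyl enol ether needed in step 11.

Step 5
Reactants: 7 methyl ketone
Product: 8 (2S)-2-(TBSO)-3-[(1R,6R)-3-(TBSO)-6-(prop-1-en-2-yl)cyclohex-2-en-1-yl]-N-methoxy-N,3-dimethylbutanamide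
Conditions: Cp2Ti(μ-CH2)(μ-Cl)AlMe2, pyridine, THF, −40 → 0 °C
Reagents that add atoms: Tebbe reagent Cp2Ti(μ-CH2)(μ-Cl)AlMe2, C[Al](C)C[Ti](Cl)(C1C=CC=C1)C1C=CC=C1
Why: Non-basic Tebbe methylenation should convert the ketone to the isopropenyl group without epimerising C11 and, at low temperature, without touching the Weinreb amide.

Step 6
Reactants: 8 Weinreb amide
Product: 9 (4S)-4-(TBSO)-5-methyl-5-[(1R,6R)-3-(TBSO)-6-(prop-1-en-2-yl)cyclohex-2-en-1-yl]hex-1-en-3-one
Conditions: CH2=CHMgBr, THF, −20 → 0 °C
Reagents that add atoms: vinylmagnesium bromide, C=C[Mg]Br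
Why: In the Weinreb ketone synthesis the chelated tetrahedral intermediate stops the addition at the vinyl ketone.

Step 7
Reactants: 9 vinyl ketone
Product: 10 cis-fused 3,7-bis(TBSO)-3-demethyl-4,10-secolongipina-3,9-dien-8-one
Conditions: second-generation Grubbs catalyst RuCl2(=CHPh)(H2IMes)(PCy3) (10 mol%), toluene, 80 °C
Reagents that add atoms: none
Why: Ring-closing metathesis of the enone vinyl group with the 1,1-disubstituted alkene, held close by the cis arrangement of the two arms, should close the seven-membered ring as the trisubstituted C9=C10 enone.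

Step 8
Reactants: 10 cycloheptenone
Product: 11 9,10-epoxy-3,7-bis(TBSO)-3-demethyl-4,10-secolongipin-3-en-8-one
Conditions: t-BuOOH, DBU, CH2Cl2, 0 → 25 °C
Reagents that add atoms: tert-butyl hydroperoxide, CC(C)(C)OO
Why: Nucleophilic (Weitz–Scheffer) epoxidation touches only the electron-poor enone and spares the silyl enol ether, and the peroxide should add to C10 anti to the C11–C1 bond, placing the epoxide oxygen on the face of H5, H7 and H11.

Step 9
Reactants: 11 epoxy ketone
Product: 12 9,10-epoxy-8-hydroxy-3,7-bis(TBSO)-3-demethyl-4,10-secolongipin-3-ene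
Conditions: Zn(BH4)2, Et2O, −20 → 0 °C
Reagents that add atoms: none
Why: In this chelation-controlled reduction zinc bridges the carbonyl and epoxide oxygens and delivers hydride from that face, which is also the face away from the C7 silyl ether, so the C8 carbinol should form trans to the epoxide oxygen and cis to C7–O.

Step 10
Reactants: 12 epoxy alcohol
Product: 13 9,10-epoxy-3,7,8-tris(TBSO)-3-demethyl-4,10-secolongipin-3-ene
Conditions: TBSOTf, 2,6-lutidine, CH2Cl2, −78 °C
Reagents that add atoms: tert-butyldimethylsilyl triflate, CC(C)(C)[Si](C)(C)OS(=O)(=O)C(F)(F)F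
Why: Silylation of the alcohol by the silyl triflate at −78 °C is much faster than Lewis-acid opening of the epoxide.

Step 11
Reactants: 13 epoxy silyl enol ether
Product: 14 9-hydroxy-7,8-bis(TBSO)-3-demethyllongipinan-3-one
Conditions: MeAlCl2 (1.2 equiv), CH2Cl2, −95 → −78 °C; then aq. NaHCO3
Reagents that add atoms: none
Why: Proposed new method: MeAlCl2 binds the epoxide oxygen and the tertiary C10–O bond lengthens while the C3 silyl enol ether, held under C10 by the cis C5/C11 ring fusion, attacks C10 through C4 from the face opposite the departing oxygen; the silyloxocarbenium ion then loses its silyl group as TBSCl, leaving the C3 ketone and the aluminium C9 alkoxide. The closest known reaction type is the Lewis-acid-initiated epoxide–olefin cyclisation terminated by an enol silyl ether (its anionic counterpart being the Stork 4-exo epoxide opening by a tethered carbanion), which has not been shown for closure of a four-membered ring. The cyclobutane closes in the 4-exo-tet mode. C10 is set by inversion at the epoxide carbon, C9 keeps the epoxide configuration and therefore ends anti to the new bond, and C4 is set by the cis ring fusion because C4 can reach C10 only on the face that carries the C11–C10 bond. The step needs C–C bond formation to outrun hydride or alkyl shift and proton loss at the incipient C10 cation, and attack at C10 rather than C9; the pre-organised, strongly nucleophilic enol ether, the temperature of −95 °C and the electron-poor C9 next to the C8 silyloxy group are relied on for this.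

Step 12
Reactants: 14 hydroxy ketone
Product: 15 9-angeloyloxy-7,8-bis(TBSO)-3-demethyllongipinan-3-one
Conditions: angelic acid, 2,4,6-Cl3C6H2COCl, Et3N, toluene, 25 °C; then 14, 80 °C
Reagents that add atoms: angelic acid, C/C=C(/C)C(=O)O
Why: Yamaguchi esterification through the mixed trichlorobenzoic anhydride, run without nucleophilic catalyst, should acylate the only free (hindered) hydroxyl without Z to E isomerisation of the angelate.

Step 13
Reactants: 15 saturated ketone
Product: 16 9-angeloyloxy-7,8-bis(TBSO)-3-demethyllongipin-1-en-3-one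
Conditions: IBX, 4-methylmorpholine N-oxide, DMSO, 25 → 45 °C
Reagents that add atoms: none
Why: IBX dehydrogenation proceeds through the enol, which can form only towards C2 because C4 is a bridgehead, so the C1=C2 enone is the only possible regioisomer.

Step 14
Reactants: 16 enone
Product: 17 9-angeloyloxy-3-hydroxy-7,8-bis(TBSO)longipin-1-ene
Conditions: MeLi, CeCl3, THF, −78 °C
Reagents that add atoms: methyllithium, [Li]C
Why: The organocerium reagent should add 1,2 to the enone carbonyl much faster than to the hindered angelate at −78 °C, from the face away from the C10 methyl; the carbinol configuration is lost in the next step.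

Step 15
Reactants: 17 tertiary allylic alcohol
Product: 18 9-angeloyloxy-7,8-bis(TBSO)longipin-2-en-1-one
Conditions: pyridinium chlorochromate (C5H5NH)[CrO3Cl], 4 Å molecular sieves, CH2Cl2, 25 °C
Reagents that add atoms: pyridinium chlorochromate, [O-][Cr](=O)(=O)Cl.c1cc[nH+]cc1
Why: In the Dauben–Babler oxidative 1,3-transposition the chromate ester of the tertiary allylic alcohol undergoes a [3,3] shift that places a chromium-bound oxygen on C1 and is oxidised there, giving the C1 ketone and the C2=C3 methyl-substituted alkene of the target.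

Step 16
Reactants: 18 bis-silyl ether
Product: 19 9-angeloyloxy-7,8-dihydroxylongipin-2-en-1-one
Conditions: HF·pyridine, pyridine, THF, 0 → 25 °C
Reagents that add atoms: none
Why: Buffered fluoride desilylation should remove both silyl ethers without acyl migration or angelate isomerisation.

Step 17
Reactants: 19 diol
Product: 20 CNP0251293.1
Conditions: isovaleric anhydride, DMAP (cat.), Et3N, CH2Cl2, −20 °C
Reagents that add atoms: isovaleric anhydride, CC(C)CC(=O)OC(=O)CC(C)C
Why: DMAP-catalysed acylation should take the C8 hydroxyl, flanked by two methine carbons, in preference to the neopentylic C7 hydroxyl next to quaternary C6.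

**Compound list**

1 | (S)-pantolactone, (3S)-3-hydroxy-4,4-dimethyloxolan-2-one | CC1(C)COC(=O)[C@H]1O | starting material
2 | (2S)-2,4-dihydroxy-N-methoxy-N,3,3-trimethylbutanamide | CON(C)C(=O)[C@@H](O)C(C)(C)CO | intermediate
3 | (2S)-2-hydroxy-N-methoxy-N,3,3-trimethyl-4-oxobutanamide (not isolated) | CON(C)C(=O)[C@@H](O)C(C)(C)C=O | intermediate
4 | (2S,4E)-2-hydroxy-N-methoxy-N,3,3-trimethyl-6-oxohept-4-enamide | CON(C)C(=O)[C@@H](O)C(C)(C)/C=C/C(C)=O | intermediate
5 | (2S,4E)-2,6-bis(TBSO)-N-methoxy-N,3,3-trimethylhepta-4,6-dienamide | CON(C)C(=O)[C@@H](O[Si](C)(C)C(C)(C)C)C(C)(C)/C=C/C(=C)O[Si](C)(C)C(C)(C)C | intermediate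
6 | methyl vinyl ketone (but-3-en-2-one) | CC(=O)C=C | starting material
7 | (2S)-3-[(1S,6R)-6-acetyl-3-(TBSO)cyclohex-2-en-1-yl]-2-(TBSO)-N-methoxy-N,3-dimethylbutanamide (ring substituents cis) | CC(=O)[C@@H]1CCC(O[Si](C)(C)C(C)(C)C)=C[C@@H]1C(C)(C)[C@H](O[Si](C)(C)C(C)(C)C)C(=O)N(C)OC | intermediate
8 | (2S)-2-(TBSO)-3-[(1R,6R)-3-(TBSO)-6-(prop-1-en-2-yl)cyclohex-2-en-1-yl]-N-methoxy-N,3-dimethylbutanamide | C=C(C)[C@@H]1CCC(O[Si](C)(C)C(C)(C)C)=C[C@@H]1C(C)(C)[C@H](O[Si](C)(C)C(C)(C)C)C(=O)N(C)OC | intermediate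
9 | (4S)-4-(TBSO)-5-methyl-5-[(1R,6R)-3-(TBSO)-6-(prop-1-en-2-yl)cyclohex-2-en-1-yl]hex-1-en-3-one | C=C(C)[C@@H]1CCC(O[Si](C)(C)C(C)(C)C)=C[C@@H]1C(C)(C)[C@H](O[Si](C)(C)C(C)(C)C)C(=O)C=C | intermediate
10 | cis-fused 3,7-bis(TBSO)-3-demethyl-4,10-secolongipina-3,9-dien-8-one (H5, H7 and H11 on one face) | O=C1C=C(C)[C@@H]2CCC(O[Si](C)(C)C(C)(C)C)=C[C@@H]2C(C)(C)[C@@H]1O[Si](C)(C)C(C)(C)C | intermediate
11 | 9,10-epoxy-3,7-bis(TBSO)-3-demethyl-4,10-secolongipin-3-en-8-one (epoxide oxygen on the face of H5, H7, H11) | O1[C@@H]2C(=O)[C@@H](O[Si](C)(C)C(C)(C)C)C(C)(C)[C@H]3C=C(O[Si](C)(C)C(C)(C)C)CC[C@H]3[C@]12C | intermediate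
12 | 9,10-epoxy-8-hydroxy-3,7-bis(TBSO)-3-demethyl-4,10-secolongipin-3-ene (C8–OH trans to the epoxide oxygen, cis to C7–O) | O1[C@@H]2[C@@H](O)[C@@H](O[Si](C)(C)C(C)(C)C)C(C)(C)[C@H]3C=C(O[Si](C)(C)C(C)(C)C)CC[C@H]3[C@]12C | intermediate
13 | 9,10-epoxy-3,7,8-tris(TBSO)-3-demethyl-4,10-secolongipin-3-ene | O1[C@@H]2[C@@H](O[Si](C)(C)C(C)(C)C)[C@@H](O[Si](C)(C)C(C)(C)C)C(C)(C)[C@H]3C=C(O[Si](C)(C)C(C)(C)C)CC[C@H]3[C@]12C | intermediate
14 | 9-hydroxy-7,8-bis(TBSO)-3-demethyllongipinan-3-one (C4, C5, C7–C11 as in the target) | O[C@@H]1[C@@H](O[Si](C)(C)C(C)(C)C)[C@@H](O[Si](C)(C)C(C)(C)C)C(C)(C)[C@@H]2[C@H]3CCC(=O)[C@@H]2[C@@]13C | intermediate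
15 | 9-angeloyloxy-7,8-bis(TBSO)-3-demethyllongipinan-3-one | C/C=C(/C)C(=O)O[C@@H]1[C@@H](O[Si](C)(C)C(C)(C)C)[C@@H](O[Si](C)(C)C(C)(C)C)C(C)(C)[C@@H]2[C@H]3CCC(=O)[C@@H]2[C@@]13C | intermediate
16 | 9-angeloyloxy-7,8-bis(TBSO)-3-demethyllongipin-1-en-3-one | C/C=C(/C)C(=O)O[C@@H]1[C@@H](O[Si](C)(C)C(C)(C)C)[C@@H](O[Si](C)(C)C(C)(C)C)C(C)(C)[C@@H]2[C@H]3C=CC(=O)[C@@H]2[C@@]13C | intermediate
17 | 9-angeloyloxy-3-hydroxy-7,8-bis(TBSO)longipin-1-ene (C3 hydroxyl syn to the C10 methyl) | C/C=C(/C)C(=O)O[C@@H]1[C@@H](O[Si](C)(C)C(C)(C)C)[C@@H](O[Si](C)(C)C(C)(C)C)C(C)(C)[C@@H]2[C@H]3C=C[C@](C)(O)[C@@H]2[C@@]13C | intermediate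
18 | 9-angeloyloxy-7,8-bis(TBSO)longipin-2-en-1-one | C/C=C(/C)C(=O)O[C@@H]1[C@@H](O[Si](C)(C)C(C)(C)C)[C@@H](O[Si](C)(C)C(C)(C)C)C(C)(C)[C@@H]2[C@H]3C(=O)C=C(C)[C@@H]2[C@@]13C | intermediate
19 | 9-angeloyloxy-7,8-dihydroxylongipin-2-en-1-one | C/C=C(/C)C(=O)O[C@@H]1[C@@H](O)[C@@H](O)C(C)(C)[C@@H]2[C@H]3C(=O)C=C(C)[C@@H]2[C@@]13C | intermediate
20 | CNP0251293.1, (4R,5S,7S,8S,9S,10R,11R)-9-angeloyloxy-7-hydroxy-8-(3-methylbutanoyloxy)longipin-2-en-1-one | C/C=C(/C)C(=O)O[C@@H]1[C@@H](OC(=O)CC(C)C)[C@@H](O)C(C)(C)[C@@H]2[C@H]3C(=O)C=C(C)[C@@H]2[C@@]13C | target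

**Total step count:** 17. **Longest linear sequence:** 17 steps, from (S)-pantolactone.

**Steps most likely to fail**

1. Step 11 (Proposed new method). The Lewis-acid-activated epoxide may rearrange (1,2-hydride shift to a C9 ketone, or proton loss to allylic alcohols) faster than the strained four-membered ring closes. The fallback uses the known anionic counterpart and sets out from 13. MeLi in THF (0 → 25 °C) should cleave only the enol silyl ether and give lithium enolate F1 regiospecifically; warming (with HMPA if needed) should then bring about the Stork-type intramolecular enolate alkylation by the epoxide (4-exo, inversion at C10), and aqueous work-up returns 14.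

2. Step 4. The catalyst may fail to control the π-face against the remote C7 centre, or its acidity may strip the dienol silyl ether before cycloaddition. The fallback moves face control to a covalent auxiliary and sets out from 5. Et2AlCl-promoted cycloaddition with (S)-3-acryloyl-4-benzyloxazolidin-2-one (the auxiliary enantiomer is assumed to be the matching one) should give imide F2. Lithium ethanethiolate exchanges the auxiliary for thioester F3, and Fukuyama coupling (MeZnI, PdCl2(PPh3)2) converts F3 into methyl ketone 7, leaving the Weinreb amide untouched.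

3. Step 13. Dehydrogenation of the hindered bicyclic ketone may be sluggish, or oxidation may spread to positions next to the ester and silyl ethers. The fallback desaturates before esterification and sets out from 14. Soft enolisation (TMSOTf, Et3N) should give bis(trimethylsilyl) compound F4, with the enol ether towards C2 only. Saegusa–Ito oxidation (Pd(OAc)2, MeCN) followed by methanolysis of the C9 silyl ether gives hydroxy enone F5, and Yamaguchi angeloylation of F5 returns to 16.

Further compounds
F1 | step 11 | lithium enolate of 13 (C3–OLi, C3=C4) | O1[C@@H]2[C@@H](O[Si](C)(C)C(C)(C)C)[C@@H](O[Si](C)(C)C(C)(C)C)C(C)(C)[C@H]3C=C(O[Li])CC[C@H]3[C@]12C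
F2 | step 4 | N-acyl oxazolidinone cycloadduct (auxiliary in place of the methyl of 7) | O=C([C@@H]1CCC(O[Si](C)(C)C(C)(C)C)=C[C@@H]1C(C)(C)[C@H](O[Si](C)(C)C(C)(C)C)C(=O)N(C)OC)N1C(=O)OC[C@@H]1Cc1ccccc1
F3 | step 4 | S-ethyl thioester corresponding to 7 | CCSC(=O)[C@@H]1CCC(O[Si](C)(C)C(C)(C)C)=C[C@@H]1C(C)(C)[C@H](O[Si](C)(C)C(C)(C)C)C(=O)N(C)OC
F4 | step 13 | 9-(trimethylsilyloxy)-3-(trimethylsilyloxy)-7,8-bis(TBSO)-3-demethyllongipin-2-ene | C[Si](C)(C)O[C@@H]1[C@@H](O[Si](C)(C)C(C)(C)C)[C@@H](O[Si](C)(C)C(C)(C)C)C(C)(C)[C@@H]2[C@H]3CC=C(O[Si](C)(C)C)[C@@H]2[C@@]13C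
F5 | step 13 | 9-hydroxy-7,8-bis(TBSO)-3-demethyllongipin-1-en-3-one | O[C@@H]1[C@@H](O[Si](C)(C)C(C)(C)C)[C@@H](O[Si](C)(C)C(C)(C)C)C(C)(C)[C@@H]2[C@H]3C=CC(=O)[C@@H]2[C@@]13C
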